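## Retrosynthetic overview

1. Target ⇐ C6 angeloylation and C16 detritylation at the end; the C8 carbinol ⇐ Markovnikov hydration of an 8(17)-methylidene ⇐ 8-ketone.
2. 8-Ketone ⇐ three-component union of a bicyclic enone, a methyl cuprate (sets C10, cis fusion) and a side-chain iodide (C9–C11 bond).
3. Ring B (enone) ⇐ aldol condensation of a 1,5-diketone ⇐ Wacker oxidation of an allyl-bearing β-silyloxy ketone.
4. Ring A ⇐ semipinacol ring expansion of a cyclopentyl 2,3-epoxy alcohol (cyclopentanol → cyclohexanone; sets C5 and C6) ⇐ 2,2-dimethylcyclopentanone + pent-1-en-4-yne (alkynylation, E-reduction, Shi epoxidation).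
5. Side chain (C11–C16, C13 stereocentre) ⇐ Ir-catalysed branched allylation of an acetaldehyde enolate equivalent by a butenediol carbonate. Ring order: A by ring expansion, then B by aldol condensation.

Assumption 1: the SMILES is taken literally, i.e. a cis-fused decalin; with labdane numbering and β = face of the C10 methyl it is 5β-H, 6α-O-angeloyl (Z), 8α-OH/8β-CH3, 9β side chain, 13R (CIP 5R,6S,8R,9R,10S,13R).

Assumption 2: the (Ra,R,R)-phosphoramidite is taken to give the (R)-branched product in step 9; if the sense is opposite, the antipodal ligand is used.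

## Route

Step 1
Reactants: 1 2,2-dimethylcyclopentan-1-one; 2 pent-1-en-4-yne
Product: 4 rac-2,2-dimethyl-1-(pent-4-en-1-yn-1-yl)cyclopentan-1-ol, via lithium acetylide 3 (not isolated)
Conditions: 2, n-BuLi, THF, −78 °C; then 1, −78 → 0 °C; H2O
Reagents that add atoms: none
Why: Acetylide 1,2-addition to a ketone that can enolise on one side only; the carbinol centre is left racemic on purpose because it becomes the C=O carbon in step 4.

Step 2
Reactants: 4 rac-2,2-dimethyl-1-(pent-4-en-1-yn-1-yl)cyclopentan-1-ol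
Product: 5 rac-2,2-dimethyl-1-[(1E)-penta-1,4-dien-1-yl]cyclopentan-1-ol
Conditions: LiAlH4, THF, 0 → 65 °C; H2O/aq NaOH work-up
Reagents that add atoms: none
Why: Alkoxide-directed trans-hydroalumination of a propargylic alcohol (LiAlH4 reduction) gives only the (E)-allylic alcohol and leaves the isolated terminal alkene alone.

Step 3
Reactants: 5 rac-2,2-dimethyl-1-[(1E)-penta-1,4-dien-1-yl]cyclopentan-1-ol
Product: 6 2,2-dimethyl-1-[(2R,3S)-3-(prop-2-en-1-yl)oxiran-2-yl]cyclopentan-1-ol (both C1 epimers)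
Conditions: ent-Shi ketone (from L-fructose, 30 mol %), Oxone, K2CO3, n-Bu4NHSO4, MeCN/DMM/aq buffer pH 10.5, 0 °C
Reagents that add atoms: potassium peroxymonosulfate (Oxone), [K+].[O-]S(=O)(=O)OO
Why: Shi asymmetric epoxidation: the chiral dioxirane attacks the trans-disubstituted alkene through a spiro transition state (the terminal alkene is inert), setting the (2R,3S)-oxirane that becomes C5/C6, whatever the configuration of the racemic carbinol.

Step 4
Reactants: 6 2,2-dimethyl-1-[(2R,3S)-3-(prop-2-en-1-yl)oxiran-2-yl]cyclopentan-1-ol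
Product: 8 (2S)-2-[(1S)-1-(tert-butyldimethylsilyloxy)but-3-en-1-yl]-3,3-dimethylcyclohexan-1-one, via free aldol 7 (not isolated)
Conditions: ZnBr2 (1.5 equiv), CH2Cl2, 0 °C → rt; then 2,6-lutidine, TBSOTf, −78 → 0 °C
Reagents that add atoms: tert-butyldimethylsilyl triflate, CC(C)(C)[Si](C)(C)OS(=O)(=O)C(F)(F)F
Why: Semipinacol ring expansion of a 2,3-epoxy alcohol (Tu / Suzuki–Tsuchihashi type): Zn(II) opens the oxirane at the carbon next to the carbinol while the more electron-rich quaternary ring carbon migrates anti to the leaving oxygen (inversion at the migration terminus, the other C–O untouched), so the trans-epoxide gives the anti β-hydroxy cyclohexanone from both carbinol epimers, and in-flask silylation blocks retro-aldol.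

Step 5
Reactants: 8 (2S)-2-[(1S)-1-(tert-butyldimethylsilyloxy)but-3-en-1-yl]-3,3-dimethylcyclohexan-1-one
Product: 9 (2S)-2-[(1S)-1-(tert-butyldimethylsilyloxy)-3-oxobutyl]-3,3-dimethylcyclohexan-1-one
Conditions: PdCl2 (10 mol %), CuCl, O2 (1 atm), DMF/H2O 7:1, rt
Reagents that add atoms: water, O
Why: Tsuji–Wacker oxidation; Markovnikov hydroxypalladation of the terminal alkene gives the methyl ketone without touching a stereocentre.

Step 6
Reactants: 9 (2S)-2-[(1S)-1-(tert-butyldimethylsilyloxy)-3-oxobutyl]-3,3-dimethylcyclohexan-1-one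
Product: 10 (4S,4aR)-4-(tert-butyldimethylsilyloxy)-5,5-dimethyl-4,4a,5,6,7,8-hexahydronaphthalen-2(3H)-one
Conditions: pyrrolidine (1.2 equiv), AcOH (0.2 equiv), toluene, 60 °C; then aq NaOAc/AcOH
Reagents that add atoms: none
Why: Intramolecular aldol condensation (Robinson-type cyclodehydration of a 1,5-diketone) through the enamine of the methyl ketone; the non-basic conditions avoid β-elimination of the silyloxy group and epimerisation at C4a.

Step 7
Reactants: 11 (E)-but-2-ene-1,4-diol
Product: 12 (E)-4-(trityloxy)but-2-en-1-ol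
Conditions: TrCl (0.33 equiv), Et3N, DMAP (cat.), CH2Cl2, 0 °C → rt (excess diol recovered)
Reagents that add atoms: trityl chloride, ClC(c1ccccc1)(c1ccccc1)c1ccccc1
Why: Statistical mono-tritylation (SN1 etherification) of a symmetric diol used in excess.

Step 8
Reactants: 12 (E)-4-(trityloxy)but-2-en-1-ol
Product: 13 methyl (E)-4-(trityloxy)but-2-en-1-yl carbonate
Conditions: ClCO2Me, pyridine, CH2Cl2, 0 °C
Reagents that add atoms: methyl chloroformate, COC(=O)Cl
Why: O-acylation with a chloroformate installs the allylic carbonate leaving group.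

Step 9
Reactants: 13 methyl (E)-4-(trityloxy)but-2-en-1-yl carbonate; 14 (ethenyloxy)trimethylsilane
Product: 16 (3R)-3-(trityloxymethyl)pent-4-en-1-ol, via aldehyde 15 (not isolated)
Conditions: [Ir(cod)Cl]2 (2 mol %), (Ra,R,R)-phosphoramidite (4 mol %, pre-activated with n-PrNH2), CsF (10 mol %), 14 (3 equiv), THF, 35 °C; then NaBH4, MeOH, 0 °C; H2O
Reagents that add atoms: none
Why: Proposed new method: Ir-catalysed branched-selective asymmetric allylic alkylation with the parent acetaldehyde enol silane as nucleophile – ionisation of the carbonate gives a cyclometalated (phosphoramidite)Ir π-allyl plus methoxide, which (with catalytic fluoride) desilylates 14, and the small soft C-enolate attacks the CH2OTr-bearing allyl terminus anti to Ir on the ligand-defined face to set C13 (R); the closest known reactions are Ir-catalysed allylic alkylations with ketone silyl enol ethers and with malonates, and the aldehyde is reduced at once to prevent a second allylation or aldol.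

Step 10
Reactants: 16 (3R)-3-(trityloxymethyl)pent-4-en-1-ol
Product: 17 (3R)-5-iodo-3-(trityloxymethyl)pent-1-ene
Conditions: I2, PPh3, imidazole, CH2Cl2, 0 °C → rt
Reagents that add atoms: iodine, II
Why: Appel-type iodination, SN2 at the primary carbon; the stereocentre is not involved.

Step 11
Reactants: 10 (4S,4aR)-4-(tert-butyldimethylsilyloxy)-5,5-dimethyl-4,4a,5,6,7,8-hexahydronaphthalen-2(3H)-one; 17 (3R)-5-iodo-3-(trityloxymethyl)pent-1-ene
Product: 19 (1R,4S,4aR,8aS)-4-(tert-butyldimethylsilyloxy)-5,5,8a-trimethyl-1-[(3R)-3-(trityloxymethyl)pent-4-en-1-yl]octahydronaphthalen-2(1H)-one, via lithium enolate 18 (not isolated)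
Conditions: MeLi (2.1 equiv), CuI (1.05 equiv), Et2O, 0 °C; 10, −40 → 0 °C; then HMPA, 17 (1.5 equiv), THF, −20 °C → rt; H2O
Reagents that add atoms: lithium dimethylcuprate (from MeLi and CuI), [Li+].C[Cu-]C
Why: Gilman conjugate addition followed by C-alkylation of the regiospecific enolate: methyl adds cis to H-5 (attack on the other face would be syn-axial to both the 4α-methyl and the 6α-silyloxy group), setting C10 and the cis ring fusion, and the enolate is alkylated on the convex β-face, cis to the new methyl and away from the C4 gem-dimethyl fold, setting C9.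

Step 12
Reactants: 19 (1R,4S,4aR,8aS)-4-(tert-butyldimethylsilyloxy)-5,5,8a-trimethyl-1-[(3R)-3-(trityloxymethyl)pent-4-en-1-yl]octahydronaphthalen-2(1H)-one
Product: 20 (1S,4S,4aR,8aR)-4-(tert-butyldimethylsilyloxy)-5,5,8a-trimethyl-2-methylidene-1-[(3R)-3-(trityloxymethyl)pent-4-en-1-yl]decahydronaphthalene
Conditions: Cp2TiMe2 (3 equiv), toluene, 75 °C, dark
Reagents that add atoms: dimethyltitanocene (Petasis reagent), C[Ti](C)(C1C=CC=C1)C1C=CC=C1
Why: Petasis methylenation, a non-basic titanium-carbene olefination that converts the hindered enolisable ketone without epimerising C9 or eliminating the β-silyloxy group.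

Step 13
Reactants: 20 (1S,4S,4aR,8aR)-4-(tert-butyldimethylsilyloxy)-5,5,8a-trimethyl-2-methylidene-1-[(3R)-3-(trityloxymethyl)pent-4-en-1-yl]decahydronaphthalene
Product: 21 (1R,2R,4S,4aR,8aS)-4-(tert-butyldimethylsilyloxy)-2,5,5,8a-tetramethyl-1-[(3R)-3-(trityloxymethyl)pent-4-en-1-yl]decahydronaphthalen-2-ol
Conditions: Mn(dpm)3 (10 mol %), PhSiH3 (1.2 equiv), O2 (1 atm), i-PrOH/CH2Cl2, 0 °C
Reagents that add atoms: dioxygen, O=O
Why: Mukaiyama hydration (metal-hydride H-atom transfer to the 1,1-disubstituted alkene, Markovnikov): the tertiary C8 radical is trapped by O2 on the α-face, opposite the syn-axial C10 methyl, giving 8α-OH/8β-CH3, while the monosubstituted vinyl group reacts much more slowly.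

Step 14
Reactants: 21 (1R,2R,4S,4aR,8aS)-4-(tert-butyldimethylsilyloxy)-2,5,5,8a-tetramethyl-1-[(3R)-3-(trityloxymethyl)pent-4-en-1-yl]decahydronaphthalen-2-ol
Product: 22 (1R,2R,4S,4aR,8aS)-2,5,5,8a-tetramethyl-1-[(3R)-3-(trityloxymethyl)pent-4-en-1-yl]decahydronaphthalene-2,4-diol
Conditions: TBAF (3 equiv), THF, 50 °C
Reagents that add atoms: none
Why: Fluoride-mediated desilylation; the trityl ether, the tertiary alcohol and the alkene are untouched.

Step 15
Reactants: 22 (1R,2R,4S,4aR,8aS)-2,5,5,8a-tetramethyl-1-[(3R)-3-(trityloxymethyl)pent-4-en-1-yl]decahydronaphthalene-2,4-diol; 23 angelic acid [(2Z)-2-methylbut-2-enoic acid]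
Product: 25 C6 angelate of diol 22 (16-O-trityl ether of the target), via mixed anhydride 24 (not isolated)
Conditions: 23, 2,4,6-Cl3C6H2COCl, Et3N, toluene, rt; then 22, toluene, 80 °C (no DMAP)
Reagents that add atoms: none
Why: Yamaguchi esterification through the mixed anhydride: only the secondary C6–OH is acylated (the tertiary C8–OH is inert), and the DMAP-free protocol keeps the (Z)-geometry of the angelate.

Step 16
Reactants: 25 C6 angelate of diol 22 (16-O-trityl ether of the target)
Product: 26 target CNP0177054.1 [(5R,6S,8R,9R,10S,13R); 6α-angeloyloxy, 8α-OH, 16-OH, cis-fused]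
Conditions: CSA (10 mol %), MeOH/CH2Cl2 1:1, 0 °C
Reagents that add atoms: none
Why: Acid-catalysed solvolysis of the trityl ether (SN1, trityl cation trapped by methanol) under conditions that leave the ester, the tertiary alcohol and both alkenes intact.

## Compound list

1 | 2,2-dimethylcyclopentan-1-one | O=C1CCCC1(C)C | starting material
2 | pent-1-en-4-yne | C=CCC#C | starting material
3 | (pent-4-en-1-yn-1-yl)lithium | [Li]C#CCC=C | intermediate
4 | rac-2,2-dimethyl-1-(pent-4-en-1-yn-1-yl)cyclopentan-1-ol | C=CCC#CC1(O)CCCC1(C)C | intermediate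
5 | rac-2,2-dimethyl-1-[(1E)-penta-1,4-dien-1-yl]cyclopentan-1-ol | C=CC/C=C/C1(O)CCCC1(C)C | intermediate
6 | 2,2-dimethyl-1-[(2R,3S)-3-(prop-2-en-1-yl)oxiran-2-yl]cyclopentan-1-ol (both C1 epimers) | C=CC[C@@H]1O[C@H]1C1(O)CCCC1(C)C | intermediate
7 | (2S)-2-[(1S)-1-hydroxybut-3-en-1-yl]-3,3-dimethylcyclohexan-1-one | O=C1CCCC(C)(C)[C@H]1[C@@H](O)CC=C | intermediate
8 | (2S)-2-[(1S)-1-(tert-butyldimethylsilyloxy)but-3-en-1-yl]-3,3-dimethylcyclohexan-1-one | O=C1CCCC(C)(C)[C@H]1[C@@H](O[Si](C)(C)C(C)(C)C)CC=C | intermediate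
9 | (2S)-2-[(1S)-1-(tert-butyldimethylsilyloxy)-3-oxobutyl]-3,3-dimethylcyclohexan-1-one | O=C1CCCC(C)(C)[C@H]1[C@@H](O[Si](C)(C)C(C)(C)C)CC(C)=O | intermediate
10 | (4S,4aR)-4-(tert-butyldimethylsilyloxy)-5,5-dimethyl-4,4a,5,6,7,8-hexahydronaphthalen-2(3H)-one | O=C1C=C2CCCC(C)(C)[C@H]2[C@@H](O[Si](C)(C)C(C)(C)C)C1 | intermediate
11 | (E)-but-2-ene-1,4-diol | OC/C=C/CO | starting material
12 | (E)-4-(trityloxy)but-2-en-1-ol | OC/C=C/COC(c1ccccc1)(c1ccccc1)c1ccccc1 | intermediate
13 | methyl (E)-4-(trityloxy)but-2-en-1-yl carbonate | COC(=O)OC/C=C/COC(c1ccccc1)(c1ccccc1)c1ccccc1 | intermediate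
14 | (ethenyloxy)trimethylsilane | C=CO[Si](C)(C)C | starting material
15 | (3R)-3-(trityloxymethyl)pent-4-enal | C=C[C@H](COC(c1ccccc1)(c1ccccc1)c1ccccc1)CC=O | intermediate
16 | (3R)-3-(trityloxymethyl)pent-4-en-1-ol | C=C[C@H](COC(c1ccccc1)(c1ccccc1)c1ccccc1)CCO | intermediate
17 | (3R)-5-iodo-3-(trityloxymethyl)pent-1-ene | C=C[C@H](COC(c1ccccc1)(c1ccccc1)c1ccccc1)CCI | intermediate
18 | lithium enolate (C8–OLi, C8=C9) of the 6α-silyloxy-4,4,10β-trimethyl-cis-decalin-8-one | [Li]OC1=C[C@@]2(C)CCCC(C)(C)[C@H]2[C@@H](O[Si](C)(C)C(C)(C)C)C1 | intermediate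
19 | (1R,4S,4aR,8aS)-4-(tert-butyldimethylsilyloxy)-5,5,8a-trimethyl-1-[(3R)-3-(trityloxymethyl)pent-4-en-1-yl]octahydronaphthalen-2(1H)-one (8-ketone; 5β-H, 6α-OTBS, 9β side chain, 10β-CH3) | C=C[C@H](COC(c1ccccc1)(c1ccccc1)c1ccccc1)CC[C@@H]1[C@@]2(C)CCCC(C)(C)[C@H]2[C@@H](O[Si](C)(C)C(C)(C)C)CC1=O | intermediate
20 | (1S,4S,4aR,8aR)-4-(tert-butyldimethylsilyloxy)-5,5,8a-trimethyl-2-methylidene-1-[(3R)-3-(trityloxymethyl)pent-4-en-1-yl]decahydronaphthalene | C=C[C@H](COC(c1ccccc1)(c1ccccc1)c1ccccc1)CC[C@@H]1[C@@]2(C)CCCC(C)(C)[C@H]2[C@@H](O[Si](C)(C)C(C)(C)C)CC1=C | intermediate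
21 | (1R,2R,4S,4aR,8aS)-4-(tert-butyldimethylsilyloxy)-2,5,5,8a-tetramethyl-1-[(3R)-3-(trityloxymethyl)pent-4-en-1-yl]decahydronaphthalen-2-ol (8α-OH, 8β-CH3) | C=C[C@H](COC(c1ccccc1)(c1ccccc1)c1ccccc1)CC[C@@H]1[C@@]2(C)CCCC(C)(C)[C@H]2[C@@H](O[Si](C)(C)C(C)(C)C)C[C@@]1(C)O | intermediate
22 | (1R,2R,4S,4aR,8aS)-2,5,5,8a-tetramethyl-1-[(3R)-3-(trityloxymethyl)pent-4-en-1-yl]decahydronaphthalene-2,4-diol | C=C[C@H](COC(c1ccccc1)(c1ccccc1)c1ccccc1)CC[C@@H]1[C@@]2(C)CCCC(C)(C)[C@H]2[C@@H](O)C[C@@]1(C)O | intermediate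
23 | angelic acid, (2Z)-2-methylbut-2-enoic acid | OC(=O)/C(C)=C\C | starting material
24 | (2Z)-2-methylbut-2-enoic 2,4,6-trichlorobenzoic anhydride | O=C(OC(=O)/C(C)=C\C)c1c(Cl)cc(Cl)cc1Cl | intermediate
25 | C6 (2Z)-2-methylbut-2-enoate of diol 22 (16-O-trityl ether of the target) | C=C[C@H](COC(c1ccccc1)(c1ccccc1)c1ccccc1)CC[C@@H]1[C@@]2(C)CCCC(C)(C)[C@H]2[C@@H](OC(=O)/C(C)=C\C)C[C@@]1(C)O | intermediate
26 | CNP0177054.1, (5R,6S,8R,9R,10S,13R)-6-angeloyloxy-5β-labd-14-ene-8,16-diol skeleton as drawn | C=C[C@H](CO)CC[C@@H]1[C@@]2(C)CCCC(C)(C)[C@H]2[C@@H](OC(=O)/C(C)=C\C)C[C@@]1(C)O | target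

## Step count and risks

Total: 16 steps. Longest linear sequence: 12 steps (steps 1–6 and 11–16); the side-chain branch is 4 steps (7–10).

The three steps most likely to fail:

Step 9 (the proposed new Ir allylation). The risks are O-allylation, double allylation and aldol reactions of the acetaldehyde enolate, and an uncertain sense of induction. The fallback uses known chemistry and sets out from carbonate 13. Under the same Ir/phosphoramidite catalyst, 13 is alkylated with dimethyl malonate (the established branched-selective malonate allylation) to dimethyl 2-[(2S)-1-(trityloxy)but-3-en-2-yl]propanedioate F1. Krapcho dealkoxycarbonylation (NaCl, wet DMSO, 150 °C) gives methyl (3R)-3-(trityloxymethyl)pent-4-enoate F2. LiAlH4 reduction comes back to the route at alcohol 16 (two steps more).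

Step 11 (C-alkylation of a hindered enolate carbon next to a quaternary centre with an unactivated iodide). Proton transfer and O-alkylation can compete. The fallback sets out from enone 10 and aldehyde 15 (isolated from step 9 before the borohydride quench). The cuprate-derived enolate is transmetalated with ZnCl2 and trapped by aldol addition to 15, giving the 11-hydroxy ketone F3 (either C11 epimer). Its O-phenyl thionocarbonate F4 (PhOC(S)Cl, pyridine) is deoxygenated under Barton–McCombie conditions (Bu3SnH, AIBN, toluene, 80 °C), coming back to the route at ketone 19.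

Step 13 (chemo- and face-selectivity of the radical hydration). The vinyl group may also be hydrated, and the conformation of the strained cis-decalin decides which face of C8 is open. The fallback sets out from alkene 20. TBAF first frees the C6 alcohol to give the 6α-hydroxy 8(17)-methylidene compound F5. The 6α-OH then directs VO(acac)2/t-BuOOH epoxidation to the α-face of the exocyclic alkene only, giving the 8α,17-epoxide F6. LiEt3BH opens the oxirane at CH2, coming back to the route at diol 22 (step 14 is then not needed).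

Further compounds

F1 | step 9 | dimethyl 2-[(2S)-1-(trityloxy)but-3-en-2-yl]propanedioate | C=C[C@H](COC(c1ccccc1)(c1ccccc1)c1ccccc1)C(C(=O)OC)C(=O)OC
F2 | step 9 | methyl (3R)-3-(trityloxymethyl)pent-4-enoate | C=C[C@H](COC(c1ccccc1)(c1ccccc1)c1ccccc1)CC(=O)OC
F3 | step 11 | 11-hydroxy ketone (aldol adduct of the C9 enolate with aldehyde 15, C11 epimers) | C=C[C@H](COC(c1ccccc1)(c1ccccc1)c1ccccc1)CC(O)[C@@H]1[C@@]2(C)CCCC(C)(C)[C@H]2[C@@H](O[Si](C)(C)C(C)(C)C)CC1=O
F4 | step 11 | O-phenyl thionocarbonate of F3 | C=C[C@H](COC(c1ccccc1)(c1ccccc1)c1ccccc1)CC(OC(=S)Oc1ccccc1)[C@@H]1[C@@]2(C)CCCC(C)(C)[C@H]2[C@@H](O[Si](C)(C)C(C)(C)C)CC1=O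
F5 | step 13 | 6α-hydroxy 8(17)-methylidene compound (desilylated 20) | C=C[C@H](COC(c1ccccc1)(c1ccccc1)c1ccccc1)CC[C@@H]1[C@@]2(C)CCCC(C)(C)[C@H]2[C@@H](O)CC1=C
F6 | step 13 | 8α,17-epoxide of F5 | C=C[C@H](COC(c1ccccc1)(c1ccccc1)c1ccccc1)CC[C@@H]1[C@@]2(C)CCCC(C)(C)[C@H]2[C@@H](O)C[C@@]1(C2)O2
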